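**Retrosynthetic overview**
- Target ⇐ acylation of the C8 hydroxyl with (E)-N-methylurocanic acid; C2=C3 ⇐ sulfoxide syn-elimination of a C3 pyridylthio handle.
- C7(Me)–O ⇐ MeLi addition to an Achmatowicz pyranone, itself made by singlet-oxygen photooxygenation of a [6](2,5)furanophane (furan C4–C7 = masked ene-dione).
- Ten-membered ring ⇐ NiCl2/CrCl2 closure of C7–C8 (2-bromofuran + C8 aldehyde).
- C1–C2 bond and the C1 stereocentre ⇐ visible-light decarboxylative radical carbothiolation of a 2-furylacrylate by the C1 carboxylic acid (key step).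
- Acid ⇐ dichloroketene [2+2] / Bredereck ring opening of (R)-α-phellandrene. Ring order: cyclohexene (bought) → ten-membered furanophane → pyranone → 4,7-oxa bridge.

Assumption: the target is taken exactly as the SMILES defines it, (1R,4R,7S,8S,10R,14R; 2E) in eunicellane numbering (C1/C10 ring fusion, C11(Me)=C12, C14 isopropyl, C2=C3(CO2Me), C4 hemiketal, C5=C6, C7(Me), C8 ester, C9), i.e. the C2 branch on C1 is cis to isopropyl and trans to the C9 branch on C10; sp3 C3 intermediates are carried as C3 epimer mixtures because C3 ends sp2.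

**Route**

Step 1
Reactants: 1 (R)-(−)-α-phellandrene
Product: 3 8,8-dichloro-2-methyl-5-(propan-2-yl)bicyclo[4.2.0]oct-2-en-7-one (cis-fused; four-membered ring anti to isopropyl), via dichloroketene 2 (not isolated)
Conditions: Cl3CCOCl, Zn dust, Et2O, ultrasound, 15–20 °C
Reagents that add atoms: trichloroacetyl chloride, ClC(=O)C(Cl)(Cl)Cl
Why: Thermal ketene–alkene [2+2] cycloaddition; dichloroketene adds to the less substituted C3=C4 bond of the diene, carbonyl carbon at the diene terminus, on the face opposite the isopropyl group, so the bought C14 centre fixes C10 (and a provisional cis C1).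

Step 2
Reactants: 3 dichlorocyclobutanone
Product: 4 2-methyl-5-(propan-2-yl)bicyclo[4.2.0]oct-2-en-7-one
Conditions: Zn dust, AcOH, 25 → 50 °C
Reagents that add atoms: none
Why: Zinc-mediated reductive dechlorination of an α,α-dichloro ketone; no stereocentre is touched.

Step 3
Reactants: 4 cyclobutanone
Product: 5 (E)-8-[(dimethylamino)methylidene]-2-methyl-5-(propan-2-yl)bicyclo[4.2.0]oct-2-en-7-one
Conditions: t-BuOCH(NMe2)2 (neat), 60 °C
Reagents that add atoms: tert-butoxybis(dimethylamino)methane, CN(C)C(OC(C)(C)C)N(C)C
Why: Bredereck aminomethylenation (condensation) at the only enolisable α-methylene of the cyclobutanone.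

Step 4
Reactants: 5 enaminone
Product: 6 methyl 2-(2,2-dimethoxyethyl)-3-methyl-6-(propan-2-yl)cyclohex-3-ene-1-carboxylate (ester cis to the acetal chain; both trans to isopropyl)
Conditions: TsOH·H2O (1.2 equiv), MeOH, 60 °C; then aq. NaHCO3
Reagents that add atoms: methanol, CO
Why: Acid-promoted methanolysis with retro-Claisen ring opening of the strained 2-aminomethylene cyclobutanone: methanol adds to the ketone, the bond to the vinylogous iminium carbon breaks and the enamine ends as the dimethyl acetal, leaving CO2Me on C1 and the C9–C8 unit on C10.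

Step 5
Reactants: 6 ester acetal
Product: 7 2-(2,2-dimethoxyethyl)-3-methyl-6-(propan-2-yl)cyclohex-3-ene-1-carboxylic acid
Conditions: LiOH, THF/MeOH/H2O, 50 °C; then cold dilute HCl to pH 4
Reagents that add atoms: lithium hydroxide, [Li+].[OH-]
Why: Ester saponification; any epimerisation at C1 is harmless because C1 becomes a planar radical in step 8.

Step 6
Reactants: 8 methyl 2-(furan-2-yl)acetate
Product: 9 methyl 2-(5-bromofuran-2-yl)acetate
Conditions: NBS, DMF, 0 °C, dark
Reagents that add atoms: N-bromosuccinimide, O=C1CCC(=O)N1Br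
Why: Electrophilic aromatic bromination at the free α-position of the 2-alkylfuran; ionic conditions avoid side-chain bromination.

Step 7
Reactants: 9 methyl 2-(5-bromofuran-2-yl)acetate
Product: 11 methyl 2-(5-bromofuran-2-yl)prop-2-enoate, via hydroxymethyl ester 10 (not isolated)
Conditions: (CH2O)n, K2CO3, n-Bu4NI (cat.), DMF, 60 °C; product kept cold over BHT
Reagents that add atoms: formaldehyde (as paraformaldehyde), C=O
Why: Base-mediated aldol-type hydroxymethylation of the arylacetate followed by E1cB dehydration (α-methylenation) gives the 2-heteroaryl acrylate.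

Step 8
Reactants: 7 carboxylic acid; 11 methyl 2-(5-bromofuran-2-yl)prop-2-enoate (2.5 equiv)
Product: 12 methyl 2-(5-bromofuran-2-yl)-3-[2-(2,2-dimethoxyethyl)-3-methyl-6-(propan-2-yl)cyclohex-3-en-1-yl]-2-(pyridin-2-ylsulfanyl)propanoate (ring CH2 cis to isopropyl and trans to the acetal chain; C3 epimers)
Conditions: 4CzIPN (2 mol%), 2,2'-dipyridyl disulfide (2 equiv), Cs2CO3 (20 mol%), MeCN, 450 nm LEDs, 20 °C, degassed
Reagents that add atoms: 2,2'-dipyridyl disulfide, c1ccc(SSc2ccccn2)nc1
Why: Proposed new method: visible-light, redox-neutral decarboxylative 1,2-carbothiolation of a 2-heteroarylacrylate with a free carboxylic acid and a disulfide – the excited photocatalyst oxidises the carboxylate of 7, loss of CO2 gives the secondary C1 radical, this nucleophilic radical adds to the CH2 terminus of 11, and the ester/furyl-stabilised tertiary radical is captured at sulfur by the disulfide (homolytic substitution, or enolate sulfenylation after reduction by the reduced photocatalyst), the pyridylthiyl radical or thiolate closing the cycle and being protonated by the next molecule of acid so that base is needed only in catalytic amount; the closest known reactions are the photoredox decarboxylative Giese addition and Barton's thiohydroxamate decarboxylative addition with thiopyridyl transfer; stereocontrol: the planar C1 radical sits in a half-chair whose C10 side chain is pseudoaxial (1,2-allylic strain with the C11 methyl) and whose isopropyl is equatorial, so axial attack anti to the C10 chain makes C2 trans to C9 and cis to isopropyl, the C1 configuration of the target, whatever the configuration of the acid.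

Step 9
Reactants: 12 sulfide acetal
Product: 13 methyl 2-(5-bromofuran-2-yl)-3-[3-methyl-2-(2-oxoethyl)-6-(propan-2-yl)cyclohex-3-en-1-yl]-2-(pyridin-2-ylsulfanyl)propanoate
Conditions: AcOH/THF/H2O (3:1:1), 40 °C
Reagents that add atoms: water, O
Why: Acid-catalysed acetal hydrolysis under conditions mild enough for the bromofuran, the sulfide and the methyl ester.

Step 10
Reactants: 13 bromofuran aldehyde
Product: 14 [6](2,5)furanophane alcohol (ten-membered carbocycle closed at C7–C8; 8S; C3 epimers)
Conditions: CrCl2 (10 equiv), NiCl2 (0.1 equiv), DMF/THF, 0.002 M, 25 °C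
Reagents that add atoms: none
Why: Nozaki–Hiyama–Kishi reaction under high dilution: zerovalent nickel inserts into the furyl C–Br bond, transmetalation gives a furyl–chromium species (trivalent chromium) that adds to the C8 aldehyde without touching ester, sulfide or alkene, closing the strained furanophane; C8 is set by macrocyclic control, the chromium-bound oxygen sitting on the periphery of the ansa chain (8S expected).

Step 11
Reactants: 14 furanophane alcohol
Product: 17 pyranone hemiketal (Achmatowicz product; C7 ketone; C4–O–C8 ring), via furan endoperoxide 15 (not isolated), via cis-enedione alcohol 16 (not isolated)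
Conditions: O2, tetraphenylporphyrin (cat.), white LED, CH2Cl2, −78 °C; then Me2S, −78 → 0 °C
Reagents that add atoms: oxygen, O=O
Why: Photo-Achmatowicz reaction: photosensitised singlet oxygen adds [4+2] to the strained 2,5-dialkylfuran far faster than to the trisubstituted alkene or the electron-poor aryl sulfide, Me2S reduces the endoperoxide to the cis-enedione and the C8 hydroxyl closes onto the C4 ketone; the hemiketal centre is fixed by the bridge.

Step 12
Reactants: 17 pyranone hemiketal
Product: 18 C7 methyl carbinol (pyranose hemiketal diol; 7S)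
Conditions: MeLi (3.5 equiv), THF, −78 °C; then aq. NH4Cl
Reagents that add atoms: methyllithium, [Li]C
Why: 1,2-Addition of MeLi to the enone carbonyl at −78 °C (the hindered α-quaternary methyl ester and the sulfide survive) from the convex face opposite the C8–C9 bond and the ansa bridge, placing the new hydroxyl cis to C9 and setting C7 (7S).

Step 13
Reactants: 18 C7 methyl carbinol
Product: 20 des-urocanoyl enoate in its pyranose hemiketal form, via sulfoxide 19 (not isolated)
Conditions: mCPBA (1.05 equiv), CH2Cl2, −78 °C; then 40 °C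
Reagents that add atoms: none
Why: Chemoselective sulfide oxidation followed by thermal sulfoxide syn-elimination; only the C2 hydrogens are available (C4 is quaternary) and the ten-membered ring allows only the E enoate with C1 and C4 cis, so both C3 epimers converge.

Step 14
Reactants: 20 des-urocanoyl enoate; 21 (E)-3-(1-methyl-1H-imidazol-4-yl)prop-2-enoic acid
Product: 23 target, via furanose tautomer 22 (not isolated)
Conditions: DCC, DMAP (cat.), CH2Cl2/DMF, 25 °C
Reagents that add atoms: none
Why: Steglich esterification coupled to ring–chain tautomerism: only the furanose tautomer offers an unhindered secondary hydroxyl (C8), so acylation drains the pyranose–furanose equilibrium into the 4,7-oxa-bridged ester, whose bridge geometry fixes C4 (4R).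

**Compound list**

1 | (R)-(−)-α-phellandrene | CC1=CC[C@H](C(C)C)C=C1 | starting material
2 | dichloroketene | O=C=C(Cl)Cl | intermediate (not isolated)
3 | 8,8-dichloro-2-methyl-5-(propan-2-yl)bicyclo[4.2.0]oct-2-en-7-one, cis-fused, anti to isopropyl | O=C1[C@@H]2[C@@H](C(C)C)CC=C(C)[C@@H]2C1(Cl)Cl | intermediate
4 | 2-methyl-5-(propan-2-yl)bicyclo[4.2.0]oct-2-en-7-one | O=C1[C@@H]2[C@@H](C(C)C)CC=C(C)[C@@H]2C1 | intermediate
5 | (E)-8-[(dimethylamino)methylidene] cyclobutanone | O=C1[C@@H]2[C@@H](C(C)C)CC=C(C)[C@@H]2/C1=C\N(C)C | intermediate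
6 | methyl 2-(2,2-dimethoxyethyl)-3-methyl-6-(propan-2-yl)cyclohex-3-ene-1-carboxylate | COC(=O)[C@@H]1[C@@H](C(C)C)CC=C(C)[C@@H]1CC(OC)OC | intermediate
7 | 2-(2,2-dimethoxyethyl)-3-methyl-6-(propan-2-yl)cyclohex-3-ene-1-carboxylic acid | OC(=O)[C@@H]1[C@@H](C(C)C)CC=C(C)[C@@H]1CC(OC)OC | intermediate
8 | methyl 2-(furan-2-yl)acetate | COC(=O)Cc1ccco1 | starting material
9 | methyl 2-(5-bromofuran-2-yl)acetate | COC(=O)Cc1ccc(Br)o1 | intermediate
10 | methyl 2-(5-bromofuran-2-yl)-3-hydroxypropanoate | COC(=O)C(CO)c1ccc(Br)o1 | intermediate (not isolated)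
11 | methyl 2-(5-bromofuran-2-yl)prop-2-enoate | COC(=O)C(=C)c1ccc(Br)o1 | intermediate
12 | pyridylthio adduct, acetal (C3 epimers) | COC(=O)C(Sc1ccccn1)(C[C@H]1[C@@H](C(C)C)CC=C(C)[C@@H]1CC(OC)OC)c1ccc(Br)o1 | intermediate
13 | pyridylthio adduct, C8 aldehyde (C3 epimers) | COC(=O)C(Sc1ccccn1)(C[C@H]1[C@@H](C(C)C)CC=C(C)[C@@H]1CC=O)c1ccc(Br)o1 | intermediate
14 | [6](2,5)furanophane alcohol, 8S (C3 epimers) | COC(=O)C1(Sc2ccccn2)C[C@H]2[C@@H](C(C)C)CC=C(C)[C@@H]2C[C@H](O)c2ccc1o2 | intermediate
15 | furan endoperoxide (one face, configuration at the two bridgeheads not assigned) | COC(=O)C1(Sc2ccccn2)C[C@H]2[C@@H](C(C)C)CC=C(C)[C@@H]2C[C@H](O)C23C=CC1(OO2)O3 | intermediate (not isolated)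
16 | cis-enedione alcohol | COC(=O)C1(Sc2ccccn2)C[C@H]2[C@@H](C(C)C)CC=C(C)[C@@H]2C[C@H](O)C(=O)/C=C\C1=O | intermediate (not isolated)
17 | pyranone hemiketal (C4–O–C8 ring, C7 ketone) | COC(=O)C1(Sc2ccccn2)C[C@H]2[C@@H](C(C)C)CC=C(C)[C@@H]2C[C@@H]2O[C@@]1(O)C=CC2=O | intermediate
18 | C7 methyl carbinol, pyranose hemiketal (7S, 8S) | COC(=O)C1(Sc2ccccn2)C[C@H]2[C@@H](C(C)C)CC=C(C)[C@@H]2C[C@@H]2O[C@@]1(O)C=C[C@]2(C)O | intermediate
19 | pyridyl sulfoxide of 18 | COC(=O)C1(S(=O)c2ccccn2)C[C@H]2[C@@H](C(C)C)CC=C(C)[C@@H]2C[C@@H]2O[C@@]1(O)C=C[C@]2(C)O | intermediate (not isolated)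
20 | des-urocanoyl (2E)-enoate, pyranose hemiketal form | COC(=O)/C1=C/[C@H]2[C@@H](C(C)C)CC=C(C)[C@@H]2C[C@@H]2O[C@@]1(O)C=C[C@]2(C)O | intermediate
21 | (E)-3-(1-methyl-1H-imidazol-4-yl)prop-2-enoic acid (N-methylurocanic acid) | OC(=O)/C=C/c1cn(C)cn1 | starting material
22 | des-urocanoyl enoate, furanose (4,7-oxa-bridged) tautomer | COC(=O)/C1=C/[C@H]2[C@@H](C(C)C)CC=C(C)[C@@H]2C[C@H](O)[C@]2(C)C=C[C@@]1(O)O2 | intermediate (not isolated)
23 | target, (1R,4R,7S,8S,10R,14R; 2E) | COC(=O)/C1=C/[C@H]2[C@@H](C(C)C)CC=C(C)[C@@H]2C[C@H](OC(=O)/C=C/c2cn(C)cn2)[C@]2(C)C=C[C@@]1(O)O2 | target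

**Step count and risks**

Total: 14 steps (12 on the main line, 2 for acrylate 11). Longest linear sequence: 12 steps (1–5, 8–14) from (R)-α-phellandrene.

The three steps most likely to fail:

Step 8 is untested. The disulfide may capture the C1 radical before it adds to 11, the adduct radical may end as the simple Giese product, and the C1 facial selectivity rests on the half-chair argument only (the minor C1 epimer would be removed at 12). The fallback uses known chemistry. It sets out from acid 7, which is converted into its Barton ester, the O-acyl thiohydroxamate F1 (2-mercaptopyridine N-oxide, DCC, CH2Cl2, 0 °C, dark). F1 is photolysed with a tungsten lamp in CH2Cl2 at 0 °C in the presence of 11 (5 equiv). This classical Barton decarboxylative radical chain addition with thiopyridyl transfer gives the same sulfide 12, with the same axial radical attack at C1, and the route is rejoined at 12.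

Step 10 closes a strained ring, and the facial selectivity at C8 in this trans-fused series is not predictable with confidence. The fallback sets out from aldehyde 13 and moves the C8 stereocontrol from the C–C bond formation to a hydride delivery. The closure is run without regard to selectivity and gives the 8-epi-furanophane alcohol F2, alone or mixed with 14. This is oxidised with Dess–Martin periodinane in CH2Cl2 to the macrocyclic furyl ketone F3. The ketone is reduced from its open face (NaBH4, CeCl3·7H2O, MeOH, −78 °C, or LiBH(s-Bu)3, THF, −78 °C), which returns to 14.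

Step 14 depends on the pyranose–furanose equilibrium and on acylating C8–OH in the presence of the hemiketal hydroxyl with a sluggish, poorly soluble acid. The fallback sets out from 20 and uses protection: PPTS in MeOH at 25 °C locks the furanose as the furanose methyl ketal F4, which has a single free secondary hydroxyl. Acylation with 21 (DCC, DMAP) gives the ketal ester F5, and CSA in wet CH2Cl2 unmasks the hemiketal to reach 23.

Further compounds
F1 | step 8 | Barton ester of acid 7 (2-thioxopyridin-1(2H)-yl ester) | S=C1C=CC=CN1OC(=O)[C@@H]1[C@@H](C(C)C)CC=C(C)[C@@H]1CC(OC)OC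
F2 | step 10 | 8-epi-furanophane alcohol (8R; C3 epimers) | COC(=O)C1(Sc2ccccn2)C[C@H]2[C@@H](C(C)C)CC=C(C)[C@@H]2C[C@@H](O)c2ccc1o2
F3 | step 10 | macrocyclic furyl ketone (C8 ketone; C3 epimers) | COC(=O)C1(Sc2ccccn2)C[C@H]2[C@@H](C(C)C)CC=C(C)[C@@H]2CC(=O)c2ccc1o2
F4 | step 14 | furanose methyl ketal with free C8 hydroxyl | COC(=O)/C1=C/[C@H]2[C@@H](C(C)C)CC=C(C)[C@@H]2C[C@H](O)[C@]2(C)C=C[C@@]1(OC)O2
F5 | step 14 | C4 methyl ketal of the target (ketal ester) | COC(=O)/C1=C/[C@H]2[C@@H](C(C)C)CC=C(C)[C@@H]2C[C@H](OC(=O)/C=C/c2cn(C)cn2)[C@]2(C)C=C[C@@]1(OC)O2
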